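## Retrosynthetic overview

- **Structural feature:** each of the two identical benzene rings carries OH on C1 and C3 and the tether on C5. The rings are joined C5 to C5' through fourteen CH2 groups, so C5 + (CH2)14 + C5' is one unbranched C16 unit with a future ring carbon at each end.
- **Late disconnections:** a methyl ester is put back on C4 of each ring and leaves last as CO2. Each arene is traced to a 2,4-dioxocyclohexanecarboxylate, one dehydrogenation below the aromatic level.
- **Key disconnection, both rings at once:** two bonds are cut in each six-membered ring. One runs from the ester-bearing carbon to the tether-bearing carbon (Michael); the other runs from the adjacent carbonyl carbon to the CH2 between the two carbonyls (Claisen). This leaves a C22 bis(methyl enone) and two dimethyl malonates.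
- **Chain:** the bis-enone comes from hexadecanedial by a double Wittig reaction, and the dialdehyde from hexadecane-1,16-diol.
- **Ring order:** no ring exists before step 3, where both carbocycles close in one operation. They are aromatised together in step 4 and lose their esters in steps 5 and 6.

Key step: step 3

Remark on the chemistry: compounds 8 and 9 are drawn as all-keto tautomers and are expected as mixtures of diastereomers and enol forms. No configuration is assigned, because every sp3 ring centre becomes sp2 in step 4.

## Route

Step 1
Reactants: 1 hexadecane-1,16-diol
Product: 2 hexadecanedial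
Conditions: TEMPO (0.2 equiv), PhI(OAc)2 (2.3 equiv), CH2Cl2, 25–35 °C; aq Na2S2O3/NaHCO3 wash; crude used the same day
Reagents that add atoms: none
Why: TEMPO/PhI(OAc)2 oxidation (oxoammonium catalysis) takes primary alcohols to aldehydes and stops there in the absence of water, and it runs near room temperature where the waxy diol dissolves as it is consumed, which a cryogenic activated-DMSO oxidation would not allow.

Step 2
Reactants: 2 hexadecanedial; 3 1-(triphenylphosphoranylidene)propan-2-one
Product: 4 (3E,19E)-docosa-3,19-diene-2,21-dione
Conditions: 3 (2.5 equiv), toluene, 80 °C; silica plug, recrystallisation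
Reagents that add atoms: 1-(triphenylphosphoranylidene)propan-2-one (compound 3), CC(=O)C=P(c1ccccc1)(c1ccccc1)c1ccccc1
Why: Double Wittig olefination with a ketone-stabilised ylide, which is too weakly basic to start aldol chemistry of the enolisable dialdehyde and gives the E-enones typical of stabilised ylides, the excess reagent ensuring that both termini react.

Step 3
Reactants: 4 (3E,19E)-docosa-3,19-diene-2,21-dione; 5 dimethyl malonate
Product: 8 dimethyl 6,6'-(tetradecane-1,14-diyl)bis(2,4-dioxocyclohexane-1-carboxylate), via bis-Michael adduct 6 (not isolated), via disodium bis-enolate 7 (not isolated)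
Conditions: 5 (3 equiv), NaOMe (3 equiv), MeOH, rt; slow addition of 4 in THF; reflux; concentrate, H2O, ether wash; cold 1 M HCl to pH 2
Reagents that add atoms: dimethyl malonate (compound 5), COC(=O)CC(=O)OC
Why: Sodiomalonate adds 1,4 to C4 and C19 of 4 (first C–C bond at each end) to give 6, and proton exchange then exposes the terminal methyl-ketone enolate, whose CH2 carbon attacks one malonate ester carbonyl and expels methoxide (second C–C bond). This is the well-known Michael–Claisen (Dieckmann-type) 3+3 annulation of alk-3-en-2-ones with malonates that leads to 5-alkylresorcinol precursors, here run at two independent termini. Each carbocycle closes in a 6-(enolendo)-exo-trig mode, whereas the competing internal enolate (C3 or C20) could only reach an ester through a four-membered ring and is therefore unproductive. C1 and C6 of each ring arise without external control (C1 is epimerisable and should settle trans to the chain, and the two remote rings are uncorrelated), which does not matter since all four centres are flattened in step 4. The step needs one malonate per enone rather than a second Michael addition or chain linking; this is secured by slow addition of 4 into excess sodiomalonate, by intramolecular closure outrunning bimolecular events, and by irreversible deprotonation to the vinylogous carboxylate 7, which withdraws the product from all equilibria. The fourteen-carbon spacer insulates the two ends from each other, and methoxide matches the methyl esters so that ester exchange is invisible.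

Step 4
Reactants: 8 dimethyl 6,6'-(tetradecane-1,14-diyl)bis(2,4-dioxocyclohexane-1-carboxylate)
Product: 10 dimethyl 6,6'-(tetradecane-1,14-diyl)bis(2,4-dihydroxybenzoate), via bis(3-bromo-2,4-dione) 9 (not isolated)
Conditions: Br2 (2.0 equiv, one per ring) in DMF added to 8 in DMF, 0 °C; rt 1 h; then 80 °C, N2; aq Na2S2O3
Reagents that add atoms: none
Why: Bromination–dehydrobromination aromatisation of a dihydroresorcinol, in which the enol is brominated at C3 to give 9, HBr in warm DMF relays the halogen to C1 or C5, and loss of HBr across the bond to C6 followed by enolisation gives the arene, with exactly one Br2 per ring to limit nuclear bromination.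

Step 5
Reactants: 10 dimethyl 6,6'-(tetradecane-1,14-diyl)bis(2,4-dihydroxybenzoate)
Product: 12 6,6'-(tetradecane-1,14-diyl)bis(2,4-dihydroxybenzoic acid), via tetrasodium salt 11 (not isolated)
Conditions: 2.5 M aq NaOH (12 equiv), MeOH, degassed, Ar, reflux; then 0 °C, 2 M HCl to pH 2; isolate without heating
Reagents that add atoms: sodium hydroxide, [Na+].[OH-]
Why: Ester saponification by acyl–oxygen cleavage, slowed here by the two ortho substituents and the phenolate charge and therefore run with excess alkali at reflux, with oxygen excluded because resorcinolate anions autoxidise, and with any early loss of carbon dioxide only anticipating step 6.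

Step 6
Reactants: 12 6,6'-(tetradecane-1,14-diyl)bis(2,4-dihydroxybenzoic acid)
Product: 13 bisnorstriatol, 5,5'-(tetradecane-1,14-diyl)bis(benzene-1,3-diol)
Conditions: 2 M aq HCl–1,4-dioxane (1:1), reflux, Ar
Reagents that add atoms: none
Why: Protodecarboxylation of a β-resorcylic acid, in which the carboxyl-bearing carbon lies ortho to one hydroxyl and para to the other so that ipso protonation is easy, and the flanking alkyl chain twists the carboxyl group out of conjugation, so that carbon dioxide leaves near 100 °C without affecting the saturated tether.

## Compound list

1 | hexadecane-1,16-diol | OCCCCCCCCCCCCCCCCO | starting material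
2 | hexadecanedial | O=CCCCCCCCCCCCCCCC=O | intermediate
3 | 1-(triphenylphosphoranylidene)propan-2-one | CC(=O)C=P(c1ccccc1)(c1ccccc1)c1ccccc1 | starting material
4 | (3E,19E)-docosa-3,19-diene-2,21-dione | CC(=O)/C=C/CCCCCCCCCCCCCC/C=C/C(C)=O | intermediate
5 | dimethyl malonate | COC(=O)CC(=O)OC | starting material
6 | tetramethyl 2,2'-(2,21-dioxodocosane-4,19-diyl)dipropanedioate (bis-Michael adduct) | CC(=O)CC(C(C(=O)OC)C(=O)OC)CCCCCCCCCCCCCCC(CC(C)=O)C(C(=O)OC)C(=O)OC | intermediate
7 | disodium bis-enolate of compound 8 | [Na+].[Na+].COC(=O)C1C(CCCCCCCCCCCCCCC2CC(=O)C=C([O-])C2C(=O)OC)CC(=O)C=C1[O-] | intermediate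
8 | dimethyl 6,6'-(tetradecane-1,14-diyl)bis(2,4-dioxocyclohexane-1-carboxylate), diastereomer and tautomer mixture | COC(=O)C1C(CCCCCCCCCCCCCCC2CC(=O)CC(=O)C2C(=O)OC)CC(=O)CC1=O | intermediate
9 | dimethyl 6,6'-(tetradecane-1,14-diyl)bis(3-bromo-2,4-dioxocyclohexane-1-carboxylate) | COC(=O)C1C(CCCCCCCCCCCCCCC2CC(=O)C(Br)C(=O)C2C(=O)OC)CC(=O)C(Br)C1=O | intermediate
10 | dimethyl 6,6'-(tetradecane-1,14-diyl)bis(2,4-dihydroxybenzoate) | COC(=O)c1c(O)cc(O)cc1CCCCCCCCCCCCCCc1cc(O)cc(O)c1C(=O)OC | intermediate
11 | tetrasodium 6,6'-(tetradecane-1,14-diyl)bis(2-hydroxy-4-oxidobenzoate) | [Na+].[Na+].[Na+].[Na+].[O-]C(=O)c1c(O)cc([O-])cc1CCCCCCCCCCCCCCc1cc([O-])cc(O)c1C([O-])=O | intermediate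
12 | 6,6'-(tetradecane-1,14-diyl)bis(2,4-dihydroxybenzoic acid) | OC(=O)c1c(O)cc(O)cc1CCCCCCCCCCCCCCc1cc(O)cc(O)c1C(=O)O | intermediate
13 | bisnorstriatol, 5,5'-(tetradecane-1,14-diyl)bis(benzene-1,3-diol) | Oc1cc(O)cc(CCCCCCCCCCCCCCc2cc(O)cc(O)c2)c1 | target

## Step count and risks

Total step count: 6
Longest linear sequence: 6 (from compound 1)

**Step 3.**
- **Risk:** the annulation may run unevenly. One terminus may stall at the open Michael stage or revert. A malonate already attached to one chain may add to an enone of another chain and link them. The low solubility of the long-chain substrate in methanol aggravates both.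
- **Fallback:** the same open-chain precursor is assembled with reversed polarity, so that the one-to-one pairing of malonate and terminus is fixed before any ring closes.
  - The fallback sets out from 2. A Knoevenagel condensation with 5 (TiCl4, pyridine, THF, 0 °C to rt) should give tetramethyl 2,2'-(hexadecane-1,16-diylidene)dipropanedioate F1.
  - A Mukaiyama–Michael addition of 2-(trimethylsilyloxy)propene (TiCl4, CH2Cl2, −78 °C, aqueous work-up) then installs the acetonyl groups.
  - The fallback comes back to the route at 6, now an isolable and purifiable compound. It is closed to 8 in a separate Dieckmann-type operation with NaOMe in MeOH–THF.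

**Step 4.**
- **Risk:** the halogen may be misallocated. A ring that has already aromatised is electron-rich and competes for bromine with a ring that is still a dione, so nuclear bromination at one end and lagging aromatisation at the other can occur together. HBr in hot DMF may also begin to cleave the esters.
- **Fallback:** the side reaction is made the method.
  - The fallback sets out from 8. Excess Br2 (at least 6 equiv) in AcOH, rt to 60 °C, drives both rings to a single exhaustively halogenated end point, dimethyl 6,6'-(tetradecane-1,14-diyl)bis(3,5-dibromo-2,4-dihydroxybenzoate) F2.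
  - Hydrogenolysis of the four C–Br bonds (H2, Pd/C, NaOAc, MeOH–THF) brings the material back to the route at 10.

**Step 5.**
- **Risk:** acyl substitution may be sluggish at an ester flanked by two ortho substituents on a phenolate-rich ring. Prolonged heating in alkali could then give incomplete cleavage and oxidative darkening.
- **Fallback:** the ester is removed before the ring becomes aromatic.
  - The fallback sets out from 8. Aqueous NaOH at reflux hydrolyses the non-aromatic β-keto esters.
  - Acidification gives 6,6'-(tetradecane-1,14-diyl)bis(2,4-dioxocyclohexane-1-carboxylic acid) F3, which is not isolated.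
  - On warming in the acidic medium it loses carbon dioxide to give 5,5'-(tetradecane-1,14-diyl)bis(cyclohexane-1,3-dione) F4.
  - Oxidative aromatisation with catalytic I2 in DMSO (80–100 °C, DMSO as terminal oxidant) comes back to the route directly at 13.

## Further compounds

F1 | step 3 | tetramethyl 2,2'-(hexadecane-1,16-diylidene)dipropanedioate | COC(=O)C(=CCCCCCCCCCCCCCCC=C(C(=O)OC)C(=O)OC)C(=O)OC
F2 | step 4 | dimethyl 6,6'-(tetradecane-1,14-diyl)bis(3,5-dibromo-2,4-dihydroxybenzoate) | COC(=O)c1c(O)c(Br)c(O)c(Br)c1CCCCCCCCCCCCCCc1c(Br)c(O)c(Br)c(O)c1C(=O)OC
F3 | step 5 | 6,6'-(tetradecane-1,14-diyl)bis(2,4-dioxocyclohexane-1-carboxylic acid) | OC(=O)C1C(CCCCCCCCCCCCCCC2CC(=O)CC(=O)C2C(=O)O)CC(=O)CC1=O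
F4 | step 5 | 5,5'-(tetradecane-1,14-diyl)bis(cyclohexane-1,3-dione) | O=C1CC(=O)CC(CCCCCCCCCCCCCCC2CC(=O)CC(=O)C2)C1
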